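**Proposed synthesis of CNP0288976.3 by ring contraction of an enantioenriched flavanone**

## Analysis of the target

The target is a formal oxidative dimer of a 2',4',4-trihydroxychalcone. Its core is a trans-2,3-disubstituted 2,3-dihydrobenzofuran (ring O1–C2–C3–C3a–C7a fused to benzo ring A). C2 carries a 4-hydroxyphenyl group, C3 a 2,4-dihydroxybenzoyl group, and C5 (para to O1) an (E)-enone that ends in a second 2,4-dihydroxyphenyl ketone.

There are two stereocentres, C2 and C3, both R, with the aryl and aroyl groups trans. C3–H is benzylic and alpha to an aryl ketone, so C3 is epimerisable and the trans arrangement is the thermodynamic one. C2 is therefore the only centre that has to be set absolutely and then protected from loss.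

The sensitive groups are:
- the benzylic C2–O1 aryl ether next to a para-hydroxyphenyl group (quinone methide formation under base, ionisation under acid);
- the 2'-hydroxychalcone (Michael acceptor, cyclisation to a flavanone);
- five free phenols (oxidation).

The difficulty is absolute control at C2 in a ring whose two substituted carbons are normally joined by a racemic radical coupling, and the attachment of two electron-rich aryl ketones to a base- and acid-labile core.

The feature the route exploits is the exocyclic carbonyl carbon on C3. Counted into the ring (O1–C2–C3–C(=O)–C3a–C7a), it gives the six-membered ring of a 2-arylchroman-4-one (flavanone) with that carbon as C4. The dihydrobenzofuran is thus a flavanone from which ring carbon C4 has been pushed out of the ring. A second feature is that both carbonyl groups carry the same 2,4-dihydroxyphenyl residue, so both aryl–C(=O) bonds can be made in one operation.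

## Retrosynthetic reasoning

14 to 13: the last operation only removes the four acetal protecting groups on the two resorcinol rings. The 4-hydroxyphenyl group on C2 is already free in 13, so no other functional group has to change on the labile, fully assembled skeleton.

13 to 9 and 12: both aryl–C(=O) bonds are cut at once, the one on the C3 carbonyl and the one on the enone carbonyl. This is possible because the two ketones carry the same aryl group. The precursor 9 is a bis(N-methoxy-N-methylamide), and the forward step is a double Weinreb ketone synthesis with one aryllithium, 12, made from bromide 11, which comes in one step from 10.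

9 to 8 to 6 and 7: the C3 amide is traced back to a methyl ester, and the free phenol to an acetate that the amidation reagent cleaves in the same flask. The C5–vinyl bond is cut next (Mizoroki–Heck reaction of aryl bromide 6 with acrylamide 7). The bromine sits on ring A throughout, so the enone carbons are added only after the stereocentres exist.

6 to 3 (key disconnection): the C3–C3a bond of the dihydrobenzofuran is cut and the ester carbon is reconnected to C3a. This regenerates the six-membered ring of flavanone 3, in which the ester carbon is the ring ketone C4. In the forward direction an oxidative 1,2-shift of the ring A carbon from C4 to C3 contracts the chromanone to the dihydrobenzofuran. It forms the C3–C3a bond, turns the ring ketone into the exocyclic carboxyl carbon and sets C3 trans to C2, all in one step. The gain is that the only stereocentre that needs a catalyst is C2 of a flavanone, for which catalytic asymmetric methods exist, and that C2 then relays its configuration to C3. The cut is placed here and not at C2–C3 or C2–O1 because those cuts require both stereocentres to be created in the ring-forming step. The acetate on the C2 aryl group is there for this step: it makes that ring electron-poor while the cationic rearrangement runs.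

3 to 1 and 2: the C2–aryl bond is cut. The forward reaction is an enantioselective conjugate addition of arylboronic acid 2 to chromone 1. It creates C2 under base-free conditions in which a flavanone cannot racemise through ring opening.

## Alternatives that were turned down

Alternative 1: the textbook, biomimetic disconnection cuts C3–C3a and C2–O1 together. In the forward direction a one-electron oxidant converts the chalcone isoliquiritigenin A1 into a phenoxyl radical. This couples through its alpha carbon with the ortho carbon of a second molecule, and the resulting quinone methide is trapped by the phenol to give the racemic trans dimer A2 in one step. It was turned down for three reasons. A radical–radical coupling offers no handle for the absolute configuration. The spin density is spread over oxygen, the ortho carbons and the alpha carbon, so several coupling modes compete. The resorcinol rings of A1 and of A2 are themselves oxidisable, so oligomers are expected, and the single step would have to be followed by a resolution.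

Alternative 2: disconnection of C2–C3. The forward key step is an intramolecular C–H insertion of the donor/acceptor carbene from aryldiazoacetate A3 into the benzylic ether C–H, catalysed by a chiral dirhodium tetracarboxylate. It gives the cis ester A4, which is then epimerised at C3. This is the route most chemists would draw for an enantioenriched 2-aryl-2,3-dihydrobenzofuran-3-carboxylate. It was turned down because A3 needs about four steps (phenylacetate, O-benzylation, diazo transfer) and arrives at the same oxidation level as 6, so nothing is gained in step count. Both stereocentres would also depend on catalyst matching at a para-oxygenated benzyl ether, where oxonium ylide formation and a 1,2-benzyl shift compete with insertion.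

Alternative 3: late dearomatisation. The flat 2-aryl-3-aroylbenzofuran A5 would be assembled by robust aromatic chemistry, and both centres would be set by asymmetric hydrogenation of C2=C3 to the cis compound A6, followed by epimerisation at C3. It was turned down because C2=C3 is tetrasubstituted, part of an aromatic furan and conjugated to the aroyl group. The reduction would have to overcome aromatic stabilisation while sparing the aryl ketone and the C–Br bond, and carbonyl reduction is expected to be faster. The enone would in any case have to be added afterwards.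

Key step: step 2

Assumption: the (S)-pyridine-oxazoline ligand is taken to give the 2R flavanone 3, by analogy with its sense of induction on cyclic enones. If the opposite sense is found, the (R)-ligand is used and nothing else changes.

## Route

Step 1
Reactants: 1 6-bromochromone; 2 (4-acetoxyphenyl)boronic acid
Product: 3 4-[(2R)-6-bromo-4-oxo-3,4-dihydro-2H-chromen-2-yl]phenyl acetate
Conditions: Pd(OCOCF3)2 (5 mol%), (S)-4-tert-butyl-2-(pyridin-2-yl)-4,5-dihydrooxazole (6 mol%), NH4PF6 (30 mol%), H2O (5 equiv), ClCH2CH2Cl, 60 °C
Reagents that add atoms: none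
Why: Enantioselective conjugate addition of an arylboronic acid to a chromone under divalent palladium/pyridine-oxazoline catalysis (aryl–palladium insertion across C2=C3, then protonation of the palladium enolate) is an established reaction type; the ligand controls the face at C2. The medium is weakly acidic and free of base, so 3 should not racemise through ring opening to the chalcone, and the C–Br bond and the acetate are inert to divalent palladium.

Step 2
Reactants: 3 4-[(2R)-6-bromo-4-oxo-3,4-dihydro-2H-chromen-2-yl]phenyl acetate
Product: 6 methyl (2R,3R)-2-(4-acetoxyphenyl)-5-bromo-2,3-dihydro-1-benzofuran-3-carboxylate, via enol ether 4 (not isolated), via iodane 5 (not isolated)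
Conditions: PhI(OAc)2 (1.2 equiv), H2SO4 (conc., 0.3 equiv), HC(OMe)3, 0 °C to rt; then H2O, NaHCO3
Reagents that add atoms: trimethyl orthoformate COC(OC)OC (ester OCH3); water O (ester carbonyl oxygen, on work-up)
Why: Acid and the orthoformate convert the ketone of 3 into enol ether 4; the trivalent iodine reagent attacks C3 of 4 on the face anti to the C2 aryl group and methanol caps C4, giving the C3-iodanyl ketal 5. In 5 the equatorial C3–I bond is antiperiplanar to the ring bond C4–C4a, so the ring A carbon C4a shifts from C4 to C3 with loss of iodobenzene, and the dimethoxycarbenium ion left at the extruded carbon is hydrolysed to the methyl ester on work-up. The closest known reaction type is the oxidative ring contraction of flavanones to methyl trans-2-aryl-2,3-dihydrobenzofuran-3-carboxylates with trivalent iodine or thallium trinitrate, a cyclic case of the 1,2-aryl shift that turns aryl ketones into arylacetic esters. The five-membered ring O1–C2–C3–C3a–C7a is not closed by a cyclisation: it results from contraction of the six-membered ring by a 1,2-shift through a phenonium-like bridged transition state, which forms C3–C3a while C4–C4a breaks. C2 is not touched, so its configuration is that of 3; C3 is set by C2, because anti attack of iodine followed by migration with inversion at C3 places the ester trans to the aryl group, and trans is also the thermodynamic epimer at this enolisable centre. The step needs migration of C4a to win over a 1,2-shift of the C2 aryl group and over loss of the C2 proton; the acetoxy substituent makes the C2 aryl group a poor migrating group and a poor stabiliser of positive charge at C2, the diequatorial conformer aligns only the ring bond with C–I, and C4a is activated by the ortho ring oxygen. The acetate, the aryl bromide and the configuration at C2 should survive the short exposure to acid at room temperature.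

Step 3
Reactants: 6 methyl (2R,3R)-2-(4-acetoxyphenyl)-5-bromo-2,3-dihydro-1-benzofuran-3-carboxylate; 7 N-methoxy-N-methylacrylamide
Product: 8 methyl (2R,3R)-2-(4-acetoxyphenyl)-5-[(E)-3-[methoxy(methyl)amino]-3-oxoprop-1-en-1-yl]-2,3-dihydro-1-benzofuran-3-carboxylate
Conditions: 7 (1.5 equiv), Pd(P(t-Bu)3)2 (3 mol%), Cy2NMe (1.5 equiv), 1,4-dioxane, 70 °C
Reagents that add atoms: none
Why: Mizoroki–Heck reaction of the aryl bromide with an electron-poor acrylamide at its terminal carbon; syn beta-hydride elimination gives the E alkene. The hindered amine and moderate temperature should leave the acetate intact and can only move C3 towards the trans configuration it already has.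

Step 4
Reactants: 8 methyl (2R,3R)-2-(4-acetoxyphenyl)-5-[(E)-3-[methoxy(methyl)amino]-3-oxoprop-1-en-1-yl]-2,3-dihydro-1-benzofuran-3-carboxylate
Product: 9 (2R,3R)-2-(4-hydroxyphenyl)-N-methoxy-5-[(E)-3-[methoxy(methyl)amino]-3-oxoprop-1-en-1-yl]-N-methyl-2,3-dihydro-1-benzofuran-3-carboxamide
Conditions: Me(MeO)NH·HCl (5 equiv), iPrMgCl (10 equiv), premixed in THF at −20 °C; then 8, −20 to 0 °C; aq. NH4Cl
Reagents that add atoms: N,O-dimethylhydroxylamine hydrochloride CNOC.Cl
Why: Aminolysis of the methyl ester by the chloromagnesium amide of N,O-dimethylhydroxylamine gives the Weinreb amide. The same reagent cleaves the aryl acetate (an activated ester), so the electron-withdrawing group needed only in step 2 leaves without a separate step. Premixing consumes the Grignard reagent before the existing amide is exposed, and C3 stays trans because that is the thermodynamic epimer even if the magnesium enolate forms.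

Step 5
Reactants: 10 4-bromobenzene-1,3-diol
Product: 11 1-bromo-2,4-bis(methoxymethoxy)benzene
Conditions: MOMCl (2.5 equiv), iPr2NEt (3 equiv), CH2Cl2, 0 °C to rt
Reagents that add atoms: chloromethyl methyl ether COCCl
Why: Standard O-alkylation of both phenols; methoxymethyl ethers tolerate aryllithium chemistry and are removed by mild acid at the end.

Step 6
Reactants: 9 (2R,3R)-2-(4-hydroxyphenyl)-N-methoxy-5-[(E)-3-[methoxy(methyl)amino]-3-oxoprop-1-en-1-yl]-N-methyl-2,3-dihydro-1-benzofuran-3-carboxamide; 11 1-bromo-2,4-bis(methoxymethoxy)benzene
Product: 13 (E)-1-[2,4-bis(methoxymethoxy)phenyl]-3-[(2R,3R)-3-[2,4-bis(methoxymethoxy)benzoyl]-2-(4-hydroxyphenyl)-2,3-dihydro-1-benzofuran-5-yl]prop-2-en-1-one, via aryllithium 12 (not isolated)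
Conditions: 11 (4.5 equiv), n-BuLi (4.4 equiv), THF, −78 °C; then 9, −78 to −40 °C; aq. NH4Cl
Reagents that add atoms: none
Why: Bromine–lithium exchange gives 12; one equivalent deprotonates the phenol and two add to the two N-methoxy-N-methylamides (Weinreb ketone synthesis), so both identical aryl ketones are formed in one operation. The chelated tetrahedral intermediates prevent over-addition and favour 1,2- over conjugate addition at the unsaturated amide; on work-up C3 keeps the trans configuration, which is also the thermodynamic one for the ketone.

Step 7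
Reactants: 13 (E)-1-[2,4-bis(methoxymethoxy)phenyl]-3-[(2R,3R)-3-[2,4-bis(methoxymethoxy)benzoyl]-2-(4-hydroxyphenyl)-2,3-dihydro-1-benzofuran-5-yl]prop-2-en-1-one
Product: 14 (E)-1-(2,4-dihydroxyphenyl)-3-[(2R,3R)-3-(2,4-dihydroxybenzoyl)-2-(4-hydroxyphenyl)-2,3-dihydro-1-benzofuran-5-yl]prop-2-en-1-one
Conditions: HCl (3 M aq.), MeOH, 45 °C
Reagents that add atoms: none
Why: Acid-catalysed acetal exchange with methanol removes the four methoxymethyl groups, a deprotection commonly used to unveil 2'-hydroxychalcones, whose chelated ortho hydroxyl resists cyclisation under these conditions. The C3 aroyl group inductively disfavours ionisation of the C2–O1 bond, and any enolisation at C3 returns the trans epimer.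

## Compound list

1 | 6-bromochromone (6-bromo-4H-chromen-4-one) | O=c1ccoc2ccc(Br)cc12 | starting material
2 | (4-acetoxyphenyl)boronic acid | CC(=O)Oc1ccc(B(O)O)cc1 | starting material
3 | 4-[(2R)-6-bromo-4-oxo-3,4-dihydro-2H-chromen-2-yl]phenyl acetate | O=C1C[C@H](c2ccc(OC(C)=O)cc2)Oc2ccc(Br)cc21 | intermediate
4 | 4-[(2R)-6-bromo-4-methoxy-2H-chromen-2-yl]phenyl acetate | COC1=C[C@H](c2ccc(OC(C)=O)cc2)Oc2ccc(Br)cc21 | intermediate
5 | 4-[(2S,3S)-3-[acetoxy(phenyl)-λ3-iodanyl]-6-bromo-4,4-dimethoxy-3,4-dihydro-2H-chromen-2-yl]phenyl acetate (iodine trans to the C2 aryl group) | COC1(OC)[C@@H](I(OC(C)=O)c2ccccc2)[C@H](c2ccc(OC(C)=O)cc2)Oc2ccc(Br)cc21 | intermediate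
6 | methyl (2R,3R)-2-(4-acetoxyphenyl)-5-bromo-2,3-dihydro-1-benzofuran-3-carboxylate | Brc1ccc2c(c1)[C@@H](C(=O)OC)[C@H](c1ccc(OC(C)=O)cc1)O2 | intermediate
7 | N-methoxy-N-methylacrylamide | C=CC(=O)N(C)OC | starting material
8 | methyl (2R,3R)-2-(4-acetoxyphenyl)-5-[(E)-3-[methoxy(methyl)amino]-3-oxoprop-1-en-1-yl]-2,3-dihydro-1-benzofuran-3-carboxylate | CON(C)C(=O)/C=C/c1ccc2c(c1)[C@@H](C(=O)OC)[C@H](c1ccc(OC(C)=O)cc1)O2 | intermediate
9 | (2R,3R)-2-(4-hydroxyphenyl)-N-methoxy-5-[(E)-3-[methoxy(methyl)amino]-3-oxoprop-1-en-1-yl]-N-methyl-2,3-dihydro-1-benzofuran-3-carboxamide | CON(C)C(=O)/C=C/c1ccc2c(c1)[C@@H](C(=O)N(C)OC)[C@H](c1ccc(O)cc1)O2 | intermediate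
10 | 4-bromobenzene-1,3-diol (4-bromoresorcinol) | Oc1ccc(Br)c(O)c1 | starting material
11 | 1-bromo-2,4-bis(methoxymethoxy)benzene | COCOc1ccc(Br)c(OCOC)c1 | intermediate
12 | [2,4-bis(methoxymethoxy)phenyl]lithium | [Li]c1ccc(OCOC)cc1OCOC | intermediate
13 | (E)-1-[2,4-bis(methoxymethoxy)phenyl]-3-[(2R,3R)-3-[2,4-bis(methoxymethoxy)benzoyl]-2-(4-hydroxyphenyl)-2,3-dihydro-1-benzofuran-5-yl]prop-2-en-1-one | COCOc1ccc(C(=O)/C=C/c2ccc3c(c2)[C@@H](C(=O)c2ccc(OCOC)cc2OCOC)[C@H](c2ccc(O)cc2)O3)c(OCOC)c1 | intermediate
14 | (E)-1-(2,4-dihydroxyphenyl)-3-[(2R,3R)-3-(2,4-dihydroxybenzoyl)-2-(4-hydroxyphenyl)-2,3-dihydro-1-benzofuran-5-yl]prop-2-en-1-one | O=C(/C=C/c1ccc2c(c1)[C@@H](C(=O)c1ccc(O)cc1O)[C@H](c1ccc(O)cc1)O2)c1ccc(O)cc1O | target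

## Step count and least certain steps

Total step count: 7. Longest linear sequence: 6 steps (steps 1, 2, 3, 4, 6 and 7 from 1); step 5 is a one-step side branch.

**Step 2 (key step).** Three processes are most likely to interfere:
- migration of the C2 aryl group in place of the ring carbon C4a, or elimination across C2–C3, both of which divert the iodanyl ketal away from ring contraction;
- acid-promoted methanolysis of the acetate, after which the freed phenol ring would be oxidised by the iodine reagent;
- partial loss of configuration at C2 through reversible ionisation of the benzylic C–O bond.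

Fallback, from 1, returning at 9: the same ring contraction is run as a photochemical Wolff rearrangement, which involves neither positive charge at C3 nor acid. Chromone 1 is arylated as in step 1 with [4-(methoxymethoxy)phenyl]boronic acid to give (2R)-6-bromo-2-[4-(methoxymethoxy)phenyl]chroman-4-one F1. Its lithium enolate (LiN(SiMe3)2, THF, −78 °C) is acylated with CF3CO2CH2CF3 to the 3-trifluoroacetyl ketone F2. Detrifluoroacetylative diazo transfer with 4-acetamidobenzenesulfonyl azide and Et3N gives the 3-diazo ketone F3. Irradiation at 365 nm in THF with N,O-dimethylhydroxylamine leads through ketene F4 to the amide, which catalytic KOt-Bu equilibrates at C3 to the trans Weinreb amide F5. A Mizoroki–Heck reaction with 7 as in step 3 gives the bis-amide F6, and HCl in MeOH removes its methoxymethyl group to give 9.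

**Step 6.** The basic aryllithium may deprotonate C3–H (benzylic and alpha to the amide) in place of adding, so the C3 amide is returned unchanged; the double addition may also stop halfway if the lithium phenoxide aggregates.

Fallback, from 6, returning at 13: the two ketones are made one after the other, and the enone arrives as a preformed unit. Ester 6 is treated as in step 4 to give (2R,3R)-5-bromo-2-(4-hydroxyphenyl)-N-methoxy-N-methyl-2,3-dihydro-1-benzofuran-3-carboxamide F7. The less basic organocerium reagent from 12 and CeCl3 converts F7 into [2,4-bis(methoxymethoxy)phenyl][(2R,3R)-5-bromo-2-(4-hydroxyphenyl)-2,3-dihydro-1-benzofuran-3-yl]methanone F8. A Mizoroki–Heck reaction of F8 with 1-[2,4-bis(methoxymethoxy)phenyl]prop-2-en-1-one F9 (from 12 and 7) under the conditions of step 3 gives 13.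

**Step 1.** Insufficient facial selectivity at C2, or slow turnover with protodeboronation of 2, is the likely problem, because chromones are sluggish acceptors.

Fallback, from 1 and 2, returning at 3: the addition is run with an achiral 2,2'-bipyridine ligand to give racemic 4-(6-bromo-4-oxo-3,4-dihydro-2H-chromen-2-yl)phenyl acetate F10. A kinetic resolution by asymmetric transfer hydrogenation (RuCl(p-cymene)(TsDPEN), HCO2H/Et3N) follows, with the catalyst enantiomer chosen so that the 2S ketone is reduced to 4-[(2S,4S)-6-bromo-4-hydroxy-3,4-dihydro-2H-chromen-2-yl]phenyl acetate F11. The unreacted 2R ketone is recovered as 3, at the price of half of the material.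

**Step 7.** Under acid the 2'-hydroxyl may add to the enone (cyclisation to a flavanone), or the benzylic C2–O1 bond may ionise with help from the free para-hydroxyphenyl group and scramble C2.

Fallback, from 10 and 9, returning at 14: the acetal groups are replaced by fluoride-labile silyl ethers, so the last step needs no strong acid. Diol 10 with TIPSCl and imidazole gives 1-bromo-2,4-bis(triisopropylsilyloxy)benzene F12. Bromine–lithium exchange at −78 °C gives the aryllithium F13, which adds twice to 9 as in step 6 to give the tetrakis(triisopropylsilyl) ether F14 of the target. Et3N·3HF in THF at room temperature then releases 14.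

## Further compounds

F1 | step 2 | (2R)-6-bromo-2-[4-(methoxymethoxy)phenyl]chroman-4-one | O=C1C[C@H](c2ccc(OCOC)cc2)Oc2ccc(Br)cc21
F2 | step 2 | (2R)-6-bromo-2-[4-(methoxymethoxy)phenyl]-3-(trifluoroacetyl)chroman-4-one (C3 epimers and enol form) | O=C1C(C(=O)C(F)(F)F)[C@H](c2ccc(OCOC)cc2)Oc2ccc(Br)cc21
F3 | step 2 | (2S)-6-bromo-3-diazo-2-[4-(methoxymethoxy)phenyl]chroman-4-one (same spatial arrangement at C2 as in F1) | O=C1C(=[N+]=[N-])[C@H](c2ccc(OCOC)cc2)Oc2ccc(Br)cc21
F4 | step 2 | (2S)-5-bromo-2-[4-(methoxymethoxy)phenyl]-3-(oxomethylidene)-2,3-dihydro-1-benzofuran | O=C=C1[C@H](c2ccc(OCOC)cc2)Oc2ccc(Br)cc21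
F5 | step 2 | (2R,3R)-5-bromo-N-methoxy-2-[4-(methoxymethoxy)phenyl]-N-methyl-2,3-dihydro-1-benzofuran-3-carboxamide | Brc1ccc2c(c1)[C@@H](C(=O)N(C)OC)[C@H](c1ccc(OCOC)cc1)O2
F6 | step 2 | (2R,3R)-N-methoxy-5-[(E)-3-[methoxy(methyl)amino]-3-oxoprop-1-en-1-yl]-2-[4-(methoxymethoxy)phenyl]-N-methyl-2,3-dihydro-1-benzofuran-3-carboxamide | CON(C)C(=O)/C=C/c1ccc2c(c1)[C@@H](C(=O)N(C)OC)[C@H](c1ccc(OCOC)cc1)O2
F7 | step 6 | (2R,3R)-5-bromo-2-(4-hydroxyphenyl)-N-methoxy-N-methyl-2,3-dihydro-1-benzofuran-3-carboxamide | Brc1ccc2c(c1)[C@@H](C(=O)N(C)OC)[C@H](c1ccc(O)cc1)O2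
F8 | step 6 | [2,4-bis(methoxymethoxy)phenyl][(2R,3R)-5-bromo-2-(4-hydroxyphenyl)-2,3-dihydro-1-benzofuran-3-yl]methanone | Brc1ccc2c(c1)[C@@H](C(=O)c1ccc(OCOC)cc1OCOC)[C@H](c1ccc(O)cc1)O2
F9 | step 6 | 1-[2,4-bis(methoxymethoxy)phenyl]prop-2-en-1-one | C=CC(=O)c1ccc(OCOC)cc1OCOC
F10 | step 1 | racemic 4-(6-bromo-4-oxo-3,4-dihydro-2H-chromen-2-yl)phenyl acetate | O=C1CC(c2ccc(OC(C)=O)cc2)Oc2ccc(Br)cc21
F11 | step 1 | 4-[(2S,4S)-6-bromo-4-hydroxy-3,4-dihydro-2H-chromen-2-yl]phenyl acetate | O[C@H]1C[C@@H](c2ccc(OC(C)=O)cc2)Oc2ccc(Br)cc21
F12 | step 7 | 1-bromo-2,4-bis(triisopropylsilyloxy)benzene | CC(C)[Si](Oc1ccc(Br)c(O[Si](C(C)C)(C(C)C)C(C)C)c1)(C(C)C)C(C)C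
F13 | step 7 | [2,4-bis(triisopropylsilyloxy)phenyl]lithium | [Li]c1ccc(O[Si](C(C)C)(C(C)C)C(C)C)cc1O[Si](C(C)C)(C(C)C)C(C)C
F14 | step 7 | (E)-1-[2,4-bis(triisopropylsilyloxy)phenyl]-3-[(2R,3R)-3-[2,4-bis(triisopropylsilyloxy)benzoyl]-2-(4-hydroxyphenyl)-2,3-dihydro-1-benzofuran-5-yl]prop-2-en-1-one | CC(C)[Si](Oc1ccc(C(=O)/C=C/c2ccc3c(c2)[C@@H](C(=O)c2ccc(O[Si](C(C)C)(C(C)C)C(C)C)cc2O[Si](C(C)C)(C(C)C)C(C)C)[C@H](c2ccc(O)cc2)O3)c(O[Si](C(C)C)(C(C)C)C(C)C)c1)(C(C)C)C(C)C
A1 | alternative 1 | isoliquiritigenin, (E)-1-(2,4-dihydroxyphenyl)-3-(4-hydroxyphenyl)prop-2-en-1-one | O=C(/C=C/c1ccc(O)cc1)c1ccc(O)cc1O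
A2 | alternative 1 | racemic trans dimer, (E)-1-(2,4-dihydroxyphenyl)-3-[trans-3-(2,4-dihydroxybenzoyl)-2-(4-hydroxyphenyl)-2,3-dihydro-1-benzofuran-5-yl]prop-2-en-1-one (both enantiomers) | O=C(/C=C/c1ccc2c(c1)C(C(=O)c1ccc(O)cc1O)C(c1ccc(O)cc1)O2)c1ccc(O)cc1O
A3 | alternative 2 | methyl 2-[5-bromo-2-[[4-(methoxymethoxy)phenyl]methoxy]phenyl]-2-diazoacetate | COC(=O)C(=[N+]=[N-])c1cc(Br)ccc1OCc1ccc(OCOC)cc1
A4 | alternative 2 | methyl (2R,3S)-5-bromo-2-[4-(methoxymethoxy)phenyl]-2,3-dihydro-1-benzofuran-3-carboxylate (cis) | Brc1ccc2c(c1)[C@H](C(=O)OC)[C@H](c1ccc(OCOC)cc1)O2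
A5 | alternative 3 | [2,4-bis(methoxymethoxy)phenyl][5-bromo-2-[4-(methoxymethoxy)phenyl]-1-benzofuran-3-yl]methanone | COCOc1ccc(-c2oc3ccc(Br)cc3c2C(=O)c2ccc(OCOC)cc2OCOC)cc1
A6 | alternative 3 | [2,4-bis(methoxymethoxy)phenyl][(2R,3S)-5-bromo-2-[4-(methoxymethoxy)phenyl]-2,3-dihydro-1-benzofuran-3-yl]methanone (cis) | Brc1ccc2c(c1)[C@H](C(=O)c1ccc(OCOC)cc1OCOC)[C@H](c1ccc(OCOC)cc1)O2
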